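## Retrosynthetic overview

1. The oxirane is made last, by epoxidation of the only electron-rich alkene (C4=C5) of diene triester 24.
2. The ten-membered ring is closed at C1=C10 by ring-closing metathesis of a terminal alkene onto the C10 acrylate, instead of the customary C6–C7 allylation macrocyclisation.
3. C7–C8 is made by a photoredox decarboxylative radical conjugate addition of an L-tartrate-derived dioxolanyl radical (C8, C9 from the chiral pool) to a γ-alkenyl butenolide; this one step sets C7 and C8.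
4. C6 comes from a catalytic asymmetric alkynylation, C14 from CO (Markovnikov hydromethoxycarbonylation of the tartrate-derived alkyne), and C13 from a Mannich/elimination methylenation.
5. Ring order: γ-lactone (as butenolide) first, ten-membered carbocycle second, oxirane third.

Assumption: (S,S)-ProPhenol is taken to give the 4R alcohol 7; if the sense is the opposite, the (R,R) ligand is used and nothing else changes.
Numbering used in names of macrocycles: germacrane numbering (ring C1–C10; lactone carbons C11, C12, C13; C14 = ester carbon on C10; C15 = methyl on C4). "1(10)E" is the ring-cis alkene (C2 and C9 on the same side, CO2Me trans to C2).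

## Route

Step 1
Reactants: 1 methyl but-2-ynoate; 2 but-3-en-1-ylmagnesium bromide
Product: 3 methyl (2E)-3-methylhepta-2,6-dienoate
Conditions: CuBr·SMe2 (1.3 equiv), THF, −78 °C; NH4Cl (aq), −78 °C
Reagents that add atoms: none
Why: Syn carbocupration of the ynoate (organocopper conjugate addition) and stereoretentive protonation at −78 °C place the butenyl chain trans to the ester, which fixes the E geometry of the future C4=C5 alkene.

Step 2
Reactants: 3 methyl (2E)-3-methylhepta-2,6-dienoate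
Product: 4 (2E)-3-methylhepta-2,6-dien-1-ol
Conditions: i-Bu2AlH (2.2 equiv), CH2Cl2, −78 → 0 °C; Rochelle salt (aq)
Reagents that add atoms: none
Why: Aluminium hydride 1,2-reduction of the enoate gives the allylic alcohol without touching either alkene.

Step 3
Reactants: 4 (2E)-3-methylhepta-2,6-dien-1-ol
Product: 5 (2E)-3-methylhepta-2,6-dienal
Conditions: MnO2 (15 equiv), CH2Cl2, rt
Reagents that add atoms: none
Why: Allylic oxidation with MnO2 stops at the enal and does not isomerise the trisubstituted alkene.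

Step 4
Reactants: 5 (2E)-3-methylhepta-2,6-dienal; 6 methyl prop-2-ynoate
Product: 7 methyl (4R,5E)-4-hydroxy-6-methyldeca-5,9-dien-2-ynoate
Conditions: (S,S)-ProPhenol (20 mol%), ZnMe2 (3 equiv), Ph3P=O (40 mol%), PhMe, 4 °C; NH4Cl (aq)
Reagents that add atoms: none
Why: Trost dinuclear zinc–ProPhenol asymmetric alkynylation delivers the zinc acetylide of 6 to one face of the enal and sets the carbinol centre that becomes C6.

Step 5
Reactants: 7 methyl (4R,5E)-4-hydroxy-6-methyldeca-5,9-dien-2-ynoate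
Product: 9 (5S)-5-[(1E)-2-methylhexa-1,5-dien-1-yl]furan-2(5H)-one, via Z-hydroxy enoate 8 (not isolated)
Conditions: H2 (1 atm, stopped at 1.0 equiv), Pd/CaCO3–Pb(OAc)2 (Lindlar catalyst), quinoline, EtOAc, 0 °C → rt; then SiO2, CH2Cl2, rt
Reagents that add atoms: none
Why: Lindlar cis-semihydrogenation of the ynoate (much faster than reduction of the isolated alkenes) gives the Z-γ-hydroxy enoate, which lactonises spontaneously; the stereocentre is untouched and only its CIP label changes.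

Step 6
Reactants: 10 dimethyl (4R,5R)-2,2-dimethyl-1,3-dioxolane-4,5-dicarboxylate
Product: 12 methyl (4R,5S)-5-ethynyl-2,2-dimethyl-1,3-dioxolane-4-carboxylate, via aldehyde ester 11 (not isolated)
Conditions: i-Bu2AlH (1.0 equiv), CH2Cl2, −78 °C; then MeOH, K2CO3, dimethyl (1-diazo-2-oxopropyl)phosphonate, −78 °C → rt
Reagents that add atoms: dimethyl (1-diazo-2-oxopropyl)phosphonate, CC(=O)C(=[N+]=[N-])P(=O)(OC)OC
Why: One-pot half-reduction and Ohira–Bestmann (Seyferth–Gilbert) homologation converts one ester into the terminal alkyne; both tartrate centres are kept because the trans-dioxolane is the thermodynamic isomer.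

Step 7
Reactants: 12 methyl (4R,5S)-5-ethynyl-2,2-dimethyl-1,3-dioxolane-4-carboxylate
Product: 13 (4R,5S)-5-ethynyl-2,2-dimethyl-1,3-dioxolane-4-carboxylic acid
Conditions: LiOH·H2O (1.5 equiv), THF/H2O, 0 °C; HCl (1 M) to pH 3
Reagents that add atoms: lithium hydroxide, [Li+].[OH-]
Why: Mild saponification at 0 °C; the α-centre becomes the radical carbon in step 9, so its integrity is not critical.

Step 8
Reactants: 13 (4R,5S)-5-ethynyl-2,2-dimethyl-1,3-dioxolane-4-carboxylic acid
Product: 14 1,3-dioxoisoindolin-2-yl (4R,5S)-5-ethynyl-2,2-dimethyl-1,3-dioxolane-4-carboxylate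
Conditions: N-hydroxyphthalimide (1.1 equiv), N,N'-diisopropylcarbodiimide (1.1 equiv), DMAP (5 mol%), CH2Cl2, 0 °C → rt
Reagents that add atoms: N-hydroxyphthalimide, O=C1c2ccccc2C(=O)N1O
Why: Carbodiimide (Steglich-type) esterification gives the redox-active ester needed for reductive decarboxylation.

Step 9
Reactants: 9 (5S)-5-[(1E)-2-methylhexa-1,5-dien-1-yl]furan-2(5H)-one; 14 1,3-dioxoisoindolin-2-yl (4R,5S)-5-ethynyl-2,2-dimethyl-1,3-dioxolane-4-carboxylate
Product: 15 (4S,5R)-4-[(4S,5S)-5-ethynyl-2,2-dimethyl-1,3-dioxolan-4-yl]-5-[(1E)-2-methylhexa-1,5-dien-1-yl]oxolan-2-one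
Conditions: Ru(bpy)3(PF6)2 (1 mol%), Hantzsch ester (1.5 equiv), CH2Cl2, blue LEDs (450 nm), rt; 14 used in 1.5-fold excess
Reagents that add atoms: none
Why: Photoredox decarboxylative Giese reaction: the nucleophilic dioxolanyl radical adds to the butenolide β-carbon anti to the γ-alkenyl group (sets C7, trans-lactone) and reacts on its own face anti to the ethynyl group (sets C8, trans-acetonide), so C6 and C9 fix all four contiguous centres.

Step 10
Reactants: 15 (4S,5R)-4-[(4S,5S)-5-ethynyl-2,2-dimethyl-1,3-dioxolan-4-yl]-5-[(1E)-2-methylhexa-1,5-dien-1-yl]oxolan-2-one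
Product: 16 methyl 2-[(4S,5S)-2,2-dimethyl-5-{(2R,3S)-2-[(1E)-2-methylhexa-1,5-dien-1-yl]-5-oxooxolan-3-yl}-1,3-dioxolan-4-yl]prop-2-enoate
Conditions: Pd(OAc)2 (2 mol%), 2-(diphenylphosphino)pyridine (30 mol%), MsOH (10 mol%), CO (10 bar), MeOH/CH2Cl2 (1:5), 45 °C
Reagents that add atoms: carbon monoxide, [C-]#[O+]; methanol, CO
Why: Palladium hydride/pyridylphosphine Markovnikov hydromethoxycarbonylation of the terminal alkyne gives the 2-substituted acrylate (C14 from CO); alkynes react far faster than the alkenes and the excess pyridylphosphine buffers the acid so the acetonide survives.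

Step 11
Reactants: 16 methyl 2-[(4S,5S)-2,2-dimethyl-5-{(2R,3S)-2-[(1E)-2-methylhexa-1,5-dien-1-yl]-5-oxooxolan-3-yl}-1,3-dioxolan-4-yl]prop-2-enoate
Product: 17 methyl (1(10)E,4E,6R,7S,8S,9S)-8,9-(isopropylidenedioxy)-13-norgermacra-1(10),4-dien-12,6-olid-14-oate
Conditions: RuCl2(H2IMes)(=CH-C6H4-2-O-i-Pr) (Hoveyda–Grubbs second-generation catalyst, 2 × 10 mol%), 1,4-benzoquinone (20 mol%), PhMe (1 mM), 90 °C, Ar sparge
Reagents that add atoms: none
Why: Ring-closing metathesis of the terminal alkene onto the acrylate closes the ten-membered ring at C1=C10; the trans-lactone and trans-acetonide hold the chain in a turn, and the ring-cis alkene (CO2Me trans to C2) is the less strained and expected product.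

Step 12
Reactants: 17 methyl (1(10)E,4E,6R,7S,8S,9S)-8,9-(isopropylidenedioxy)-13-norgermacra-1(10),4-dien-12,6-olid-14-oate
Product: 21 methyl (1(10)E,4E,6R,7S,8S,9S)-8,9-(isopropylidenedioxy)germacra-1(10),4,11(13)-trien-12,6-olid-14-oate, via lithium enolate 18 (not isolated), via Mannich base 19 (not isolated), via trimethylammonium iodide 20 (not isolated)
Conditions: LiN(SiMe3)2 (1.2 equiv), THF, −78 °C; Me2N=CH2+ I− (3 equiv), −78 °C → rt; MeI (10 equiv), rt; NaHCO3 (aq)/CH2Cl2, rt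
Reagents that add atoms: N,N-dimethylmethyleneiminium iodide (Eschenmoser's salt), C=[N+](C)C.[I-]
Why: Kinetic lactone enolate formation (the enoate has no α-hydrogen and its γ-CH2 is anti to the carbonyl), Mannich reaction with Eschenmoser's salt, then quaternisation and Hofmann-type elimination give the α-methylene lactone; C7 is not epimerisable.

Step 13
Reactants: 21 methyl (1(10)E,4E,6R,7S,8S,9S)-8,9-(isopropylidenedioxy)germacra-1(10),4,11(13)-trien-12,6-olid-14-oate
Product: 22 methyl (1(10)E,4E,6R,7R,8S,9S)-8,9-dihydroxygermacra-1(10),4,11(13)-trien-12,6-olid-14-oate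
Conditions: AcOH/H2O (4:1), 45 °C
Reagents that add atoms: none
Why: Mild acid-catalysed acetal hydrolysis frees the 8,9-diol without ionising the allylic lactone C6–O bond or protonating the trisubstituted alkene.

Step 14
Reactants: 22 methyl (1(10)E,4E,6R,7R,8S,9S)-8,9-dihydroxygermacra-1(10),4,11(13)-trien-12,6-olid-14-oate
Product: 23 methyl (1(10)E,4E,6R,7R,8S,9S)-9-acetoxy-8-hydroxygermacra-1(10),4,11(13)-trien-12,6-olid-14-oate
Conditions: Ac2O (1.1 equiv), pyridine, CH2Cl2, −20 °C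
Reagents that add atoms: acetic anhydride, CC(=O)OC(C)=O
Why: Regioselective acylation: the allylic 9-OH next to the planar C10 is less hindered than the 8-OH, which sits between two sp3 methines beside the lactone, so limiting Ac2O at low temperature acetylates O9.

Step 15
Reactants: 23 methyl (1(10)E,4E,6R,7R,8S,9S)-9-acetoxy-8-hydroxygermacra-1(10),4,11(13)-trien-12,6-olid-14-oate
Product: 24 methyl (1(10)E,4E,6R,7S,8S,9S)-9-acetoxy-8-(2-methylprop-2-enoyloxy)germacra-1(10),4,11(13)-trien-12,6-olid-14-oate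
Conditions: methacrylic anhydride (3 equiv), DMAP (0.5 equiv), Et3N (3 equiv), BHT (cat.), CH2Cl2, 0 °C → rt
Reagents that add atoms: methacrylic anhydride, CC(=C)C(=O)OC(=O)C(C)=C
Why: DMAP-catalysed acylation of the remaining hindered 8-OH with excess anhydride outpaces acetyl migration and installs the methacrylate.

Step 16
Reactants: 24 methyl (1(10)E,4E,6R,7S,8S,9S)-9-acetoxy-8-(2-methylprop-2-enoyloxy)germacra-1(10),4,11(13)-trien-12,6-olid-14-oate
Product: 25 methyl (1(10)E,4R,5R,6S,7R,8S,9S)-9-acetoxy-4,5-epoxy-8-(2-methylprop-2-enoyloxy)germacra-1(10),11(13)-dien-12,6-olid-14-oate (CNP0153978.3)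
Conditions: mCPBA (1.2 equiv), CH2Cl2, 0 °C
Reagents that add atoms: 3-chloroperbenzoic acid, OOC(=O)c1cccc(Cl)c1
Why: Prilezhaev epoxidation attacks only the electron-rich trisubstituted C4=C5 alkene (the other three alkenes are conjugated to esters), from the outward face of the E-alkene, as in related germacranolide 4,5-epoxidations, to give the 4R,5R oxirane syn to the C6–O bond.

## Compound list

1 | methyl but-2-ynoate | CC#CC(=O)OC | starting material
2 | but-3-en-1-ylmagnesium bromide | C=CCC[Mg]Br | starting material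
3 | methyl (2E)-3-methylhepta-2,6-dienoate | COC(=O)/C=C(\C)CCC=C | intermediate
4 | (2E)-3-methylhepta-2,6-dien-1-ol | OC/C=C(\C)CCC=C | intermediate
5 | (2E)-3-methylhepta-2,6-dienal | O=C/C=C(\C)CCC=C | intermediate
6 | methyl prop-2-ynoate | C#CC(=O)OC | starting material
7 | methyl (4R,5E)-4-hydroxy-6-methyldeca-5,9-dien-2-ynoate | COC(=O)C#C[C@H](O)/C=C(\C)CCC=C | intermediate
8 | methyl (2Z,4S,5E)-4-hydroxy-6-methyldeca-2,5,9-trienoate (not isolated) | COC(=O)/C=C\[C@H](O)/C=C(\C)CCC=C | intermediate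
9 | (5S)-5-[(1E)-2-methylhexa-1,5-dien-1-yl]furan-2(5H)-one | O=C1C=C[C@@H](/C=C(\C)CCC=C)O1 | intermediate
10 | dimethyl (4R,5R)-2,2-dimethyl-1,3-dioxolane-4,5-dicarboxylate (acetonide of dimethyl L-tartrate) | COC(=O)[C@@H]1OC(C)(C)O[C@H]1C(=O)OC | starting material
11 | methyl (4R,5R)-5-formyl-2,2-dimethyl-1,3-dioxolane-4-carboxylate (not isolated) | O=C[C@@H]1OC(C)(C)O[C@H]1C(=O)OC | intermediate
12 | methyl (4R,5S)-5-ethynyl-2,2-dimethyl-1,3-dioxolane-4-carboxylate | C#C[C@@H]1OC(C)(C)O[C@H]1C(=O)OC | intermediate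
13 | (4R,5S)-5-ethynyl-2,2-dimethyl-1,3-dioxolane-4-carboxylic acid | C#C[C@@H]1OC(C)(C)O[C@H]1C(=O)O | intermediate
14 | 1,3-dioxoisoindolin-2-yl (4R,5S)-5-ethynyl-2,2-dimethyl-1,3-dioxolane-4-carboxylate | C#C[C@@H]1OC(C)(C)O[C@H]1C(=O)ON1C(=O)c2ccccc2C1=O | intermediate
15 | (4S,5R)-4-[(4S,5S)-5-ethynyl-2,2-dimethyl-1,3-dioxolan-4-yl]-5-[(1E)-2-methylhexa-1,5-dien-1-yl]oxolan-2-one | C#C[C@@H]1OC(C)(C)O[C@H]1[C@H]1CC(=O)O[C@@H]1/C=C(\C)CCC=C | intermediate
16 | methyl 2-[(4S,5S)-2,2-dimethyl-5-{(2R,3S)-2-[(1E)-2-methylhexa-1,5-dien-1-yl]-5-oxooxolan-3-yl}-1,3-dioxolan-4-yl]prop-2-enoate | C=C(C(=O)OC)[C@@H]1OC(C)(C)O[C@H]1[C@H]1CC(=O)O[C@@H]1/C=C(\C)CCC=C | intermediate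
17 | methyl (1(10)E,4E,6R,7S,8S,9S)-8,9-(isopropylidenedioxy)-13-norgermacra-1(10),4-dien-12,6-olid-14-oate (ring-cis C1=C10, trans-lactone, trans-acetonide) | COC(=O)/C1=C/CC/C(C)=C/[C@H]2OC(=O)C[C@@H]2[C@@H]2OC(C)(C)O[C@@H]12 | intermediate
18 | lithium enolate of 17 (C11=C12–OLi; not isolated) | [Li+].COC(=O)/C1=C/CC/C(C)=C/[C@H]2OC([O-])=C[C@@H]2[C@@H]2OC(C)(C)O[C@@H]12 | intermediate
19 | methyl (1(10)E,4E,6R,7S,8S,9S)-13-(dimethylamino)-8,9-(isopropylidenedioxy)germacra-1(10),4-dien-12,6-olid-14-oate (C11 epimers; not isolated) | COC(=O)/C1=C/CC/C(C)=C/[C@H]2OC(=O)C(CN(C)C)[C@@H]2[C@@H]2OC(C)(C)O[C@@H]12 | intermediate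
20 | N-methyl quaternary ammonium iodide of 19 (not isolated) | [I-].COC(=O)/C1=C/CC/C(C)=C/[C@H]2OC(=O)C(C[N+](C)(C)C)[C@@H]2[C@@H]2OC(C)(C)O[C@@H]12 | intermediate
21 | methyl (1(10)E,4E,6R,7S,8S,9S)-8,9-(isopropylidenedioxy)germacra-1(10),4,11(13)-trien-12,6-olid-14-oate | COC(=O)/C1=C/CC/C(C)=C/[C@H]2OC(=O)C(=C)[C@@H]2[C@@H]2OC(C)(C)O[C@@H]12 | intermediate
22 | methyl (1(10)E,4E,6R,7R,8S,9S)-8,9-dihydroxygermacra-1(10),4,11(13)-trien-12,6-olid-14-oate | COC(=O)/C1=C/CC/C(C)=C/[C@H]2OC(=O)C(=C)[C@@H]2[C@H](O)[C@H]1O | intermediate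
23 | methyl (1(10)E,4E,6R,7R,8S,9S)-9-acetoxy-8-hydroxygermacra-1(10),4,11(13)-trien-12,6-olid-14-oate | COC(=O)/C1=C/CC/C(C)=C/[C@H]2OC(=O)C(=C)[C@@H]2[C@H](O)[C@H]1OC(C)=O | intermediate
24 | methyl (1(10)E,4E,6R,7S,8S,9S)-9-acetoxy-8-(2-methylprop-2-enoyloxy)germacra-1(10),4,11(13)-trien-12,6-olid-14-oate | COC(=O)/C1=C/CC/C(C)=C/[C@H]2OC(=O)C(=C)[C@@H]2[C@H](OC(=O)C(C)=C)[C@H]1OC(C)=O | intermediate
25 | methyl (1(10)E,4R,5R,6S,7R,8S,9S)-9-acetoxy-4,5-epoxy-8-(2-methylprop-2-enoyloxy)germacra-1(10),11(13)-dien-12,6-olid-14-oate (CNP0153978.3) | C=C(C)C(=O)O[C@H]1[C@H]2C(=C)C(=O)O[C@@H]2[C@H]2O[C@]2(C)CC/C=C(/C(=O)OC)[C@@H]1OC(C)=O | target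

## Step count and risks

Total step count: 16 (steps 1–5 west fragment, 6–8 east fragment, 9–16 union and endgame).
Longest linear sequence: 13 steps (steps 1–5, then 9–16).

Steps most likely to fail:

Step 11 (ring-closing metathesis). The acrylate partner is hindered and electron-poor, and a ten-membered ring must form, so oligomerisation or the ring-trans alkene are real possibilities. The fallback swaps the order of the two key bond formations; it sets out from 9 and 13 and comes back at 17. Acid 13 is hydromethoxycarbonylated as in step 10 to (4R,5S)-5-[1-(methoxycarbonyl)ethenyl]-2,2-dimethyl-1,3-dioxolane-4-carboxylic acid F1. Cross-metathesis of excess F1 with the terminal alkene of 9 (RuCl2(H2IMes)(=CH-C6H4-2-O-i-Pr), CH2Cl2, 40 °C) forms the C1=C10 enoate intermolecularly, where ring strain plays no part, giving (4R,5S)-5-{(1E,5E)-1-(methoxycarbonyl)-5-methyl-6-[(2S)-5-oxo-2,5-dihydrofuran-2-yl]hexa-1,5-dien-1-yl}-2,2-dimethyl-1,3-dioxolane-4-carboxylic acid F2. N-Hydroxyphthalimide and N,N'-diisopropylcarbodiimide convert it into the 1,3-dioxoisoindolin-2-yl ester of that acid F3. Irradiation of F3 at 1 mM with Ru(bpy)3(PF6)2 and slowly added Hantzsch ester then closes the ring by intramolecular decarboxylative radical conjugate addition (C7–C8, trans-lactone and trans-acetonide as in step 9) and gives 17.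

Step 14 (regioselective acetylation). The two secondary hydroxyls may not differ enough toward Ac2O, and acetyl migration can erode the ratio. The fallback is a protecting-group detour with a bulkier electrophile; it sets out from 22 and comes back at 24. TBSCl/imidazole (DMF, 0 °C) silylates the less hindered allylic 9-OH to give methyl (1(10)E,4E,6R,7R,8S,9S)-9-[(tert-butyldimethylsilyl)oxy]-8-hydroxygermacra-1(10),4,11(13)-trien-12,6-olid-14-oate F4. Methacrylic anhydride/DMAP acylates O8 to give methyl (1(10)E,4E,6R,7S,8S,9S)-9-[(tert-butyldimethylsilyl)oxy]-8-(2-methylprop-2-enoyloxy)germacra-1(10),4,11(13)-trien-12,6-olid-14-oate F5. HF·pyridine (THF, 0 °C; acidic, so no acyl migration) frees methyl (1(10)E,4E,6R,7S,8S,9S)-9-hydroxy-8-(2-methylprop-2-enoyloxy)germacra-1(10),4,11(13)-trien-12,6-olid-14-oate F6, and Ac2O/DMAP gives 24. If the silyl group goes to O8 instead, the two acylations are simply run in the opposite order.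

Step 16 (face selectivity of the epoxidation). The macrocycle may expose the other face of C4=C5 to the peracid. The fallback reaches the epoxide through a halohydrin, which places the oxygen on the face opposite to the one an electrophile attacks; it sets out from 24 and comes back at 25. NBS in DME/H2O (0 °C) forms the bromonium ion on the exposed face and water opens it anti at the tertiary C4, giving methyl (1(10)E,4R,5S,6S,7R,8S,9S)-9-acetoxy-5-bromo-4-hydroxy-8-(2-methylprop-2-enoyloxy)germacra-1(10),11(13)-dien-12,6-olid-14-oate F7. Ag2O (CH2Cl2, rt) then closes the oxirane with inversion at C5 to give 25.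

## Further compounds

F1 | step 11 | (4R,5S)-5-[1-(methoxycarbonyl)ethenyl]-2,2-dimethyl-1,3-dioxolane-4-carboxylic acid | C=C(C(=O)OC)[C@@H]1OC(C)(C)O[C@H]1C(=O)O
F2 | step 11 | (4R,5S)-5-{(1E,5E)-1-(methoxycarbonyl)-5-methyl-6-[(2S)-5-oxo-2,5-dihydrofuran-2-yl]hexa-1,5-dien-1-yl}-2,2-dimethyl-1,3-dioxolane-4-carboxylic acid | COC(=O)/C(=C/CC/C(C)=C/[C@H]1OC(=O)C=C1)[C@@H]1OC(C)(C)O[C@H]1C(=O)O
F3 | step 11 | 1,3-dioxoisoindolin-2-yl ester of F2 | COC(=O)/C(=C/CC/C(C)=C/[C@H]1OC(=O)C=C1)[C@@H]1OC(C)(C)O[C@H]1C(=O)ON1C(=O)c2ccccc2C1=O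
F4 | step 14 | methyl (1(10)E,4E,6R,7R,8S,9S)-9-[(tert-butyldimethylsilyl)oxy]-8-hydroxygermacra-1(10),4,11(13)-trien-12,6-olid-14-oate | COC(=O)/C1=C/CC/C(C)=C/[C@H]2OC(=O)C(=C)[C@@H]2[C@H](O)[C@H]1O[Si](C)(C)C(C)(C)C
F5 | step 14 | methyl (1(10)E,4E,6R,7S,8S,9S)-9-[(tert-butyldimethylsilyl)oxy]-8-(2-methylprop-2-enoyloxy)germacra-1(10),4,11(13)-trien-12,6-olid-14-oate | COC(=O)/C1=C/CC/C(C)=C/[C@H]2OC(=O)C(=C)[C@@H]2[C@H](OC(=O)C(C)=C)[C@H]1O[Si](C)(C)C(C)(C)C
F6 | step 14 | methyl (1(10)E,4E,6R,7S,8S,9S)-9-hydroxy-8-(2-methylprop-2-enoyloxy)germacra-1(10),4,11(13)-trien-12,6-olid-14-oate | COC(=O)/C1=C/CC/C(C)=C/[C@H]2OC(=O)C(=C)[C@@H]2[C@H](OC(=O)C(C)=C)[C@H]1O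
F7 | step 16 | methyl (1(10)E,4R,5S,6S,7R,8S,9S)-9-acetoxy-5-bromo-4-hydroxy-8-(2-methylprop-2-enoyloxy)germacra-1(10),11(13)-dien-12,6-olid-14-oate | COC(=O)/C1=C/CC[C@@](C)(O)[C@@H](Br)[C@H]2OC(=O)C(=C)[C@@H]2[C@H](OC(=O)C(C)=C)[C@H]1OC(C)=O
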